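**Retrosynthetic overview** (azaphilone numbering: O2, C1, C3, C4, C4a, C5–C8, C8a; ring A = pyran, ring B = carbocycle)
1. Last C–C bond: Knoevenagel condensation of the C5 methylene of the left 6,8-dione half with the (E)-enal side chain of the right half; the four phenol silyl ethers come off last.
2. Each half is a 1,5-dihydro-azaphilone, made from an azaphilone by hydride addition at C1; the orsellinate enters as its bis-silyl acid chloride (on O7 left, on O6 right).
3. The two azaphilones (7S left, 7R right) come from one achiral keto-aldehyde by flavin-dependent monooxygenase hydroxylative dearomatisation. This sets the first stereocentre on the existing ring B and closes ring A in the same operation.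
4. Right half only: a ketoreductase sets C6 (cis to 7-OH); a lipase removes the side-chain acetate and MnO2 gives the enal.
5. The keto-aldehyde comes from 2,6-dimethoxytoluene (borylation, bromination, formylation, demethylation), Sonogashira coupling with an (E)-enynol, lipase acetylation and carbonyl-assisted alkyne hydration.

Assumption: (E)-pent-2-en-4-yn-1-ol (8) is bought as the pure E isomer, and the two monooxygenases, the ketoreductase and the lipase are used as isolated recombinant or commercial preparations.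

**Route**

Step 1
Reactants: 1 2,6-dimethoxytoluene
Product: 2 2-(3,5-dimethoxy-4-methylphenyl)-4,4,5,5-tetramethyl-1,3,2-dioxaborolane
Conditions: B2pin2 (1.0 equiv), [Ir(OMe)(cod)]2 (1.5 mol %), dtbpy (3 mol %), THF, 80 °C
Reagents that add atoms: bis(pinacolato)diboron, CC1(C)OB(OC1(C)C)B1OC(C)(C)C(C)(C)O1
Why: Iridium-catalysed C–H borylation is sterically governed and takes the only ring C–H without an ortho substituent, para to the methyl group.

Step 2
Reactants: 2 2-(3,5-dimethoxy-4-methylphenyl)-4,4,5,5-tetramethyl-1,3,2-dioxaborolane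
Product: 3 5-bromo-1,3-dimethoxy-2-methylbenzene
Conditions: CuBr2 (3 equiv), MeOH/H2O 1:1, 80 °C
Reagents that add atoms: copper dibromide, Br[Cu]Br
Why: Copper-mediated ipso-bromodeboronation puts bromine exactly where boron was, a position that electrophilic bromination of the arene would not reach.

Step 3
Reactants: 3 5-bromo-1,3-dimethoxy-2-methylbenzene
Product: 5 6-bromo-2,4-dimethoxy-3-methylbenzaldehyde, via aryl iminium chloride 4 (not isolated)
Conditions: POCl3 (2 equiv), DMF, 0 to 90 °C; then ice-water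
Reagents that add atoms: N,N-dimethylformamide, CN(C)C=O; water, O
Why: Vilsmeier–Haack formylation goes ortho/para to the two methoxy groups, and the two open ring positions are equivalent by symmetry.

Step 4
Reactants: 5 6-bromo-2,4-dimethoxy-3-methylbenzaldehyde
Product: 7 6-bromo-2,4-dihydroxy-3-methylbenzaldehyde, via aryl bis(dibromoborinate) 6 (not isolated)
Conditions: BBr3 (4 equiv), CH2Cl2, −78 °C to rt; then H2O
Reagents that add atoms: none
Why: BBr3 ether cleavage frees both phenols, while the aldehyde and the aryl bromide are inert to it.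

Step 5
Reactants: 7 6-bromo-2,4-dihydroxy-3-methylbenzaldehyde; 8 (E)-pent-2-en-4-yn-1-ol
Product: 9 2,4-dihydroxy-6-[(E)-5-hydroxypent-3-en-1-ynyl]-3-methylbenzaldehyde
Conditions: Pd(PPh3)2Cl2 (5 mol %), CuI (5 mol %), Et3N (3 equiv), DMF, 55 °C
Reagents that add atoms: none
Why: Sonogashira coupling of the aryl bromide with the terminal alkyne; the side chain is coupled as the free alcohol because an allylic acetate would ionise on palladium.

Step 6
Reactants: 9 2,4-dihydroxy-6-[(E)-5-hydroxypent-3-en-1-ynyl]-3-methylbenzaldehyde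
Product: 10 (E)-5-(2-formyl-3,5-dihydroxy-4-methylphenyl)pent-2-en-4-ynyl acetate
Conditions: Candida antarctica lipase B (immobilised), vinyl acetate (5 equiv), MTBE, 30 °C
Reagents that add atoms: vinyl acetate, CC(=O)OC=C
Why: Lipase-catalysed transesterification acylates only the primary allylic alcohol, because phenols are not acyl acceptors for the enzyme, so no phenol protection is needed.

Step 7
Reactants: 10 (E)-5-(2-formyl-3,5-dihydroxy-4-methylphenyl)pent-2-en-4-ynyl acetate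
Product: 12 (E)-5-(2-formyl-3,5-dihydroxy-4-methylphenyl)-4-oxopent-2-enyl acetate, via 2-benzopyrylium trifluoroacetate 11 (not isolated)
Conditions: Au(OAc)3 (5 mol %), TFA (5 equiv), ClCH2CH2Cl, rt, 15 min; then H2O/MeCN, rt
Reagents that add atoms: water, O
Why: Gold-catalysed 6-endo-dig cycloisomerisation of the o-alkynylbenzaldehyde followed by hydrolytic ring opening is a carbonyl-directed alkyne hydration that places the ketone on the carbon remote from the arene.

Step 8
Reactants: 12 (E)-5-(2-formyl-3,5-dihydroxy-4-methylphenyl)-4-oxopent-2-enyl acetate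
Product: 14 (E)-3-[(7S)-7-hydroxy-7-methyl-6,8-dioxo-7,8-dihydro-6H-isochromen-3-yl]allyl acetate, via (S)-o-quinol 13 (not isolated)
Conditions: flavin-dependent monooxygenase (panel-selected for the 7S alcohol), NADP+ (1 mol %), Na2HPO3 (2 equiv), phosphite dehydrogenase, air, K2HPO4/KH2PO4 buffer pH 8.0, 5 % DMSO, 30 °C
Reagents that add atoms: dioxygen, O=O
Why: Flavin-dependent monooxygenase hydroxylative dearomatisation hydroxylates C7 on the enzyme-chosen face (giving 7S, the first stereocentre), and the o-quinol closes ring A by enol attack on the aldehyde and loss of water.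

Step 9
Reactants: 12 (E)-5-(2-formyl-3,5-dihydroxy-4-methylphenyl)-4-oxopent-2-enyl acetate
Product: 16 (E)-3-[(7R)-7-hydroxy-7-methyl-6,8-dioxo-7,8-dihydro-6H-isochromen-3-yl]allyl acetate, via (R)-o-quinol 15 (not isolated)
Conditions: flavin-dependent monooxygenase (panel-selected for the 7R alcohol), NADP+ (1 mol %), Na2HPO3 (2 equiv), phosphite dehydrogenase, air, K2HPO4/KH2PO4 buffer pH 8.0, 5 % DMSO, 30 °C
Reagents that add atoms: dioxygen, O=O
Why: The stereocomplementary flavin-dependent monooxygenase performs the same hydroxylative dearomatisation on the opposite face and sets 7R, again with spontaneous closure of ring A.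

Step 10
Reactants: 17 orsellinic acid
Product: 18 tert-butyldimethylsilyl 2,4-bis(tert-butyldimethylsilyloxy)-6-methylbenzoate
Conditions: TBSCl (3.5 equiv), imidazole (7 equiv), DMF, rt to 40 °C
Reagents that add atoms: tert-butyl(chloro)dimethylsilane, CC(C)(C)[Si](C)(C)Cl
Why: Imidazole-promoted silylation protects both phenols as fluoride-labile ethers and gives a silyl ester that can be turned directly into the acid chloride.

Step 11
Reactants: 18 tert-butyldimethylsilyl 2,4-bis(tert-butyldimethylsilyloxy)-6-methylbenzoate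
Product: 19 2,4-bis(tert-butyldimethylsilyloxy)-6-methylbenzoyl chloride
Conditions: (COCl)2 (1.2 equiv), DMF (cat.), CH2Cl2, 0 °C to rt; volatiles removed, used crude
Reagents that add atoms: oxalyl chloride, O=C(Cl)C(Cl)=O
Why: Oxalyl chloride with catalytic DMF converts the silyl ester into the acid chloride under neutral conditions, so the aryl silyl ethers survive.

Step 12
Reactants: 14 (E)-3-[(7S)-7-hydroxy-7-methyl-6,8-dioxo-7,8-dihydro-6H-isochromen-3-yl]allyl acetate; 19 2,4-bis(tert-butyldimethylsilyloxy)-6-methylbenzoyl chloride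
Product: 20 (7S)-3-[(E)-3-acetoxyprop-1-enyl]-7-methyl-6,8-dioxo-7,8-dihydro-6H-isochromen-7-yl 2,4-bis(tert-butyldimethylsilyloxy)-6-methylbenzoate
Conditions: Et3N (3 equiv), DMAP (0.2 equiv), CH2Cl2, 0 °C to rt
Reagents that add atoms: none
Why: DMAP-catalysed acylation of the acidic tertiary C7 alcohol, which sits between two flat carbonyl carbons, by the electron-rich aroyl chloride; no bond to C7 is broken, so 7S is kept.

Step 13
Reactants: 20 (7S)-3-[(E)-3-acetoxyprop-1-enyl]-7-methyl-6,8-dioxo-7,8-dihydro-6H-isochromen-7-yl 2,4-bis(tert-butyldimethylsilyloxy)-6-methylbenzoate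
Product: 21 (7S)-3-[(E)-3-acetoxyprop-1-enyl]-7-methyl-6,8-dioxo-5,6,7,8-tetrahydro-1H-isochromen-7-yl 2,4-bis(tert-butyldimethylsilyloxy)-6-methylbenzoate
Conditions: Hantzsch ester (diethyl 2,6-dimethyl-1,4-dihydropyridine-3,5-dicarboxylate, 1.3 equiv), (PhO)2P(O)OH (20 mol %), CH2Cl2, 0 °C to rt
Reagents that add atoms: none
Why: Brønsted-acid-catalysed transfer hydrogenation, in which protonation at O6 makes a 2-benzopyrylium ion that takes hydride at its unsubstituted C1 and the dienol then ketonises at C5; C7 is not involved.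

Step 14
Reactants: 16 (E)-3-[(7R)-7-hydroxy-7-methyl-6,8-dioxo-7,8-dihydro-6H-isochromen-3-yl]allyl acetate
Product: 22 (E)-3-[(7R)-7-hydroxy-7-methyl-6,8-dioxo-5,6,7,8-tetrahydro-1H-isochromen-3-yl]allyl acetate
Conditions: Hantzsch ester (1.3 equiv), (PhO)2P(O)OH (20 mol %), CH2Cl2, 0 °C to rt
Reagents that add atoms: none
Why: The same transfer hydrogenation of the protonated azaphilone delivers hydride to C1 and leaves the C7 stereocentre untouched.

Step 15
Reactants: 22 (E)-3-[(7R)-7-hydroxy-7-methyl-6,8-dioxo-5,6,7,8-tetrahydro-1H-isochromen-3-yl]allyl acetate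
Product: 23 (E)-3-[(6R,7R)-6,7-dihydroxy-7-methyl-8-oxo-5,6,7,8-tetrahydro-1H-isochromen-3-yl]allyl acetate
Conditions: ketoreductase (NADPH-dependent, panel-selected for the 6R alcohol), NADP+ (1 mol %), iPrOH (10 vol %), K2HPO4/KH2PO4 buffer pH 7.0, 5 % DMSO, 30 °C
Reagents that add atoms: none
Why: Ketoreductase reduction of the isolated C6 ketone (the vinylogous-ester C8 carbonyl is inert) with enzyme-controlled hydride delivery anti to the C7 hydroxyl sets 6R and the cis diol, with isopropanol recycling the cofactor.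

Step 16
Reactants: 23 (E)-3-[(6R,7R)-6,7-dihydroxy-7-methyl-8-oxo-5,6,7,8-tetrahydro-1H-isochromen-3-yl]allyl acetate; 19 2,4-bis(tert-butyldimethylsilyloxy)-6-methylbenzoyl chloride
Product: 24 (6R,7R)-3-[(E)-3-acetoxyprop-1-enyl]-7-hydroxy-7-methyl-8-oxo-5,6,7,8-tetrahydro-1H-isochromen-6-yl 2,4-bis(tert-butyldimethylsilyloxy)-6-methylbenzoate
Conditions: Et3N (3 equiv), DMAP (0.2 equiv), CH2Cl2, 0 °C to rt
Reagents that add atoms: none
Why: DMAP-catalysed esterification is selective for the secondary C6 alcohol over the tertiary C7 alcohol, and no bond to a stereocentre is broken.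

Step 17
Reactants: 24 (6R,7R)-3-[(E)-3-acetoxyprop-1-enyl]-7-hydroxy-7-methyl-8-oxo-5,6,7,8-tetrahydro-1H-isochromen-6-yl 2,4-bis(tert-butyldimethylsilyloxy)-6-methylbenzoate
Product: 25 (6R,7R)-7-hydroxy-3-[(E)-3-hydroxyprop-1-enyl]-7-methyl-8-oxo-5,6,7,8-tetrahydro-1H-isochromen-6-yl 2,4-bis(tert-butyldimethylsilyloxy)-6-methylbenzoate
Conditions: Candida antarctica lipase B (immobilised), n-BuOH (5 equiv), MTBE, 35 °C
Reagents that add atoms: none
Why: Lipase-catalysed alcoholysis cleaves only the unhindered primary acetate at neutral pH and leaves the hindered aryl ester, the aryl silyl ethers and the base-sensitive core alone.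

Step 18
Reactants: 25 (6R,7R)-7-hydroxy-3-[(E)-3-hydroxyprop-1-enyl]-7-methyl-8-oxo-5,6,7,8-tetrahydro-1H-isochromen-6-yl 2,4-bis(tert-butyldimethylsilyloxy)-6-methylbenzoate
Product: 26 (6R,7R)-7-hydroxy-7-methyl-8-oxo-3-[(E)-3-oxoprop-1-enyl]-5,6,7,8-tetrahydro-1H-isochromen-6-yl 2,4-bis(tert-butyldimethylsilyloxy)-6-methylbenzoate
Conditions: MnO2 (15 equiv), CH2Cl2, rt
Reagents that add atoms: none
Why: MnO2 oxidises only the allylic primary alcohol to the (E)-enal, since the tertiary alcohol cannot be oxidised.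

Step 19
Reactants: 21 (7S)-3-[(E)-3-acetoxyprop-1-enyl]-7-methyl-6,8-dioxo-5,6,7,8-tetrahydro-1H-isochromen-7-yl 2,4-bis(tert-butyldimethylsilyloxy)-6-methylbenzoate; 26 (6R,7R)-7-hydroxy-7-methyl-8-oxo-3-[(E)-3-oxoprop-1-enyl]-5,6,7,8-tetrahydro-1H-isochromen-6-yl 2,4-bis(tert-butyldimethylsilyloxy)-6-methylbenzoate
Product: 27 tetrakis(tert-butyldimethylsilyl) ether of the target
Conditions: ethylenediammonium diacetate (20 mol %), 4 Å molecular sieves, CH2Cl2, rt
Reagents that add atoms: none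
Why: Knoevenagel condensation of the vinylogous 1,3-dione C5 methylene with the enal, which under reversible conditions should settle on the isomer with the dienyl chain syn to the C6 carbonyl (Z, away from C4–H) while the enal E geometry is retained.

Step 20
Reactants: 27 tetrakis(tert-butyldimethylsilyl) ether of the target
Product: 28 CNP0283591.2 (target)
Conditions: HF·pyridine (excess), pyridine, THF, 0 °C to rt
Reagents that add atoms: none
Why: Fluoride cleavage of the four aryl silyl ethers under pyridine-buffered conditions spares the acetate, both aryl esters and the dienol ethers.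

**Compound list**

1 | 2,6-dimethoxytoluene | COc1cccc(OC)c1C | starting material
2 | 2-(3,5-dimethoxy-4-methylphenyl)-4,4,5,5-tetramethyl-1,3,2-dioxaborolane | COc1cc(cc(OC)c1C)B1OC(C)(C)C(C)(C)O1 | intermediate
3 | 5-bromo-1,3-dimethoxy-2-methylbenzene | COc1cc(Br)cc(OC)c1C | intermediate
4 | (6-bromo-2,4-dimethoxy-3-methylbenzylidene)dimethyliminium chloride | C[N+](C)=Cc1c(Br)cc(OC)c(C)c1OC.[Cl-] | intermediate (not isolated)
5 | 6-bromo-2,4-dimethoxy-3-methylbenzaldehyde | COc1cc(Br)c(C=O)c(OC)c1C | intermediate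
6 | 5-bromo-4-formyl-2-methyl-1,3-phenylene bis(dibromoborinate) | Cc1c(OB(Br)Br)cc(Br)c(C=O)c1OB(Br)Br | intermediate (not isolated)
7 | 6-bromo-2,4-dihydroxy-3-methylbenzaldehyde | Cc1c(O)cc(Br)c(C=O)c1O | intermediate
8 | (E)-pent-2-en-4-yn-1-ol | OC/C=C/C#C | starting material
9 | 2,4-dihydroxy-6-[(E)-5-hydroxypent-3-en-1-ynyl]-3-methylbenzaldehyde | OC/C=C/C#Cc1cc(O)c(C)c(O)c1C=O | intermediate
10 | (E)-5-(2-formyl-3,5-dihydroxy-4-methylphenyl)pent-2-en-4-ynyl acetate | CC(=O)OC/C=C/C#Cc1cc(O)c(C)c(O)c1C=O | intermediate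
11 | 3-[(E)-3-acetoxyprop-1-enyl]-6,8-dihydroxy-7-methylisochromenylium trifluoroacetate | CC(=O)OC/C=C/c1cc2cc(O)c(C)c(O)c2c[o+]1.[O-]C(=O)C(F)(F)F | intermediate (not isolated)
12 | (E)-5-(2-formyl-3,5-dihydroxy-4-methylphenyl)-4-oxopent-2-enyl acetate | CC(=O)OC/C=C/C(=O)Cc1cc(O)c(C)c(O)c1C=O | intermediate
13 | (E)-5-[(4S)-2-formyl-4,5-dihydroxy-4-methyl-3-oxocyclohexa-1,5-dienyl]-4-oxopent-2-enyl acetate, the (S)-o-quinol | CC(=O)OC/C=C/C(=O)CC1=C(C=O)C(=O)[C@@](C)(O)C(O)=C1 | intermediate (not isolated)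
14 | (E)-3-[(7S)-7-hydroxy-7-methyl-6,8-dioxo-7,8-dihydro-6H-isochromen-3-yl]allyl acetate | CC(=O)OC/C=C/C1=CC2=CC(=O)[C@](C)(O)C(=O)C2=CO1 | intermediate
15 | (E)-5-[(4R)-2-formyl-4,5-dihydroxy-4-methyl-3-oxocyclohexa-1,5-dienyl]-4-oxopent-2-enyl acetate, the (R)-o-quinol | CC(=O)OC/C=C/C(=O)CC1=C(C=O)C(=O)[C@](C)(O)C(O)=C1 | intermediate (not isolated)
16 | (E)-3-[(7R)-7-hydroxy-7-methyl-6,8-dioxo-7,8-dihydro-6H-isochromen-3-yl]allyl acetate | CC(=O)OC/C=C/C1=CC2=CC(=O)[C@@](C)(O)C(=O)C2=CO1 | intermediate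
17 | orsellinic acid (2,4-dihydroxy-6-methylbenzoic acid) | Cc1cc(O)cc(O)c1C(=O)O | starting material
18 | tert-butyldimethylsilyl 2,4-bis(tert-butyldimethylsilyloxy)-6-methylbenzoate | Cc1cc(O[Si](C)(C)C(C)(C)C)cc(O[Si](C)(C)C(C)(C)C)c1C(=O)O[Si](C)(C)C(C)(C)C | intermediate
19 | 2,4-bis(tert-butyldimethylsilyloxy)-6-methylbenzoyl chloride | Cc1cc(O[Si](C)(C)C(C)(C)C)cc(O[Si](C)(C)C(C)(C)C)c1C(Cl)=O | intermediate
20 | (7S)-3-[(E)-3-acetoxyprop-1-enyl]-7-methyl-6,8-dioxo-7,8-dihydro-6H-isochromen-7-yl 2,4-bis(tert-butyldimethylsilyloxy)-6-methylbenzoate | CC(=O)OC/C=C/C1=CC2=CC(=O)[C@](C)(OC(=O)c3c(C)cc(O[Si](C)(C)C(C)(C)C)cc3O[Si](C)(C)C(C)(C)C)C(=O)C2=CO1 | intermediate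
21 | (7S)-3-[(E)-3-acetoxyprop-1-enyl]-7-methyl-6,8-dioxo-5,6,7,8-tetrahydro-1H-isochromen-7-yl 2,4-bis(tert-butyldimethylsilyloxy)-6-methylbenzoate (drawn as the keto tautomer) | CC(=O)OC/C=C/C1=CC2=C(CO1)C(=O)[C@@](C)(OC(=O)c1c(C)cc(O[Si](C)(C)C(C)(C)C)cc1O[Si](C)(C)C(C)(C)C)C(=O)C2 | intermediate
22 | (E)-3-[(7R)-7-hydroxy-7-methyl-6,8-dioxo-5,6,7,8-tetrahydro-1H-isochromen-3-yl]allyl acetate | CC(=O)OC/C=C/C1=CC2=C(CO1)C(=O)[C@](C)(O)C(=O)C2 | intermediate
23 | (E)-3-[(6R,7R)-6,7-dihydroxy-7-methyl-8-oxo-5,6,7,8-tetrahydro-1H-isochromen-3-yl]allyl acetate | CC(=O)OC/C=C/C1=CC2=C(CO1)C(=O)[C@](C)(O)[C@H](O)C2 | intermediate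
24 | (6R,7R)-3-[(E)-3-acetoxyprop-1-enyl]-7-hydroxy-7-methyl-8-oxo-5,6,7,8-tetrahydro-1H-isochromen-6-yl 2,4-bis(tert-butyldimethylsilyloxy)-6-methylbenzoate | CC(=O)OC/C=C/C1=CC2=C(CO1)C(=O)[C@](C)(O)[C@H](OC(=O)c1c(C)cc(O[Si](C)(C)C(C)(C)C)cc1O[Si](C)(C)C(C)(C)C)C2 | intermediate
25 | (6R,7R)-7-hydroxy-3-[(E)-3-hydroxyprop-1-enyl]-7-methyl-8-oxo-5,6,7,8-tetrahydro-1H-isochromen-6-yl 2,4-bis(tert-butyldimethylsilyloxy)-6-methylbenzoate | OC/C=C/C1=CC2=C(CO1)C(=O)[C@](C)(O)[C@H](OC(=O)c1c(C)cc(O[Si](C)(C)C(C)(C)C)cc1O[Si](C)(C)C(C)(C)C)C2 | intermediate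
26 | (6R,7R)-7-hydroxy-7-methyl-8-oxo-3-[(E)-3-oxoprop-1-enyl]-5,6,7,8-tetrahydro-1H-isochromen-6-yl 2,4-bis(tert-butyldimethylsilyloxy)-6-methylbenzoate | O=C/C=C/C1=CC2=C(CO1)C(=O)[C@](C)(O)[C@H](OC(=O)c1c(C)cc(O[Si](C)(C)C(C)(C)C)cc1O[Si](C)(C)C(C)(C)C)C2 | intermediate
27 | tetrakis(tert-butyldimethylsilyl) ether of the target (left half 7S, C5 alkylidene Z; right half 6R,7R) | CC(=O)OC/C=C/C1=CC2=C(CO1)C(=O)[C@@](C)(OC(=O)c1c(C)cc(O[Si](C)(C)C(C)(C)C)cc1O[Si](C)(C)C(C)(C)C)C(=O)/C2=C\C=C\C1=CC2=C(CO1)C(=O)[C@](C)(O)[C@H](OC(=O)c1c(C)cc(O[Si](C)(C)C(C)(C)C)cc1O[Si](C)(C)C(C)(C)C)C2 | intermediate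
28 | CNP0283591.2 | CC(=O)OC/C=C/C1=CC2=C(CO1)C(=O)[C@@](C)(OC(=O)c1c(C)cc(O)cc1O)C(=O)/C2=C\C=C\C1=CC2=C(CO1)C(=O)[C@](C)(O)[C@H](OC(=O)c1c(C)cc(O)cc1O)C2 | target

**Totals**

Total step count: 20. Longest linear sequence: 15 steps (1, 2, 3, 4, 5, 6, 7, 9, 14, 15, 16, 17, 18, 19, 20).

**Three steps most likely to fail**

Step 13 (hydride addition at C1 of the acylated azaphilone). The reversible protonation may not activate 20 enough, or hydride may go to other conjugated positions. Fallback: setting out from 20, O6 is silylated with TMSOTf (CH2Cl2, −78 °C) to give the discrete 6-trimethylsilyloxy-2-benzopyrylium triflate F1. This takes hydride from Bu4NBH4 at C1 to give the trimethylsilyl dienol ether F2. Work-up with pH 7 buffer hydrolyses the silyl enol ether and the route is rejoined at 21.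

Step 15 (ketoreductase reduction at C6). The acidic C5 methylene and the bulk of the substrate may leave no panel enzyme with useful rate or the wanted facial sense. Fallback by substrate control: setting out from 16, TESOTf and 2,6-lutidine give the 7-triethylsilyl ether of the azaphilone F3. Hantzsch ester reduction as in step 14 gives the silyloxy dione F4. NaBH4 with CeCl3·7H2O (MeOH, −78 °C) should add hydride to C6 anti to the axial C7–OSiEt3 bond (polar Felkin–Anh) and give the cis hydroxy silyl ether F5. HF·pyridine removes the silyl group and the route is rejoined at 23.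

Step 19 (Knoevenagel union). The electrophilic product may take up a second molecule of 21, or may rest as its 2H-pyran valence isomer or the wrong alkene isomer. Fallback by a directed, stepwise aldol: setting out from 21, TBSOTf and Et3N give the tert-butyldimethylsilyl dienol ether F6. This adds through C5 to enal 26 under BF3·OEt2 (CH2Cl2, −78 °C, Mukaiyama aldol) to give the β-hydroxy ketone F7 as a diastereomer mixture. PPTS-catalysed dehydration then returns to 27.

**Further compounds**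

F1 | step 13 | (7S)-3-[(E)-3-acetoxyprop-1-enyl]-7-[2,4-bis(tert-butyldimethylsilyloxy)-6-methylbenzoyloxy]-7-methyl-8-oxo-6-(trimethylsilyloxy)-7,8-dihydroisochromenylium triflate | CC(=O)OC/C=C/C1=CC2=C(C=[O+]1)C(=O)[C@@](C)(OC(=O)c1c(C)cc(O[Si](C)(C)C(C)(C)C)cc1O[Si](C)(C)C(C)(C)C)C(O[Si](C)(C)C)=C2.[O-]S(=O)(=O)C(F)(F)F
F2 | step 13 | (7S)-3-[(E)-3-acetoxyprop-1-enyl]-7-methyl-8-oxo-6-(trimethylsilyloxy)-7,8-dihydro-1H-isochromen-7-yl 2,4-bis(tert-butyldimethylsilyloxy)-6-methylbenzoate | CC(=O)OC/C=C/C1=CC2=C(CO1)C(=O)[C@@](C)(OC(=O)c1c(C)cc(O[Si](C)(C)C(C)(C)C)cc1O[Si](C)(C)C(C)(C)C)C(O[Si](C)(C)C)=C2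
F3 | step 15 | (E)-3-[(7R)-7-methyl-6,8-dioxo-7-(triethylsilyloxy)-7,8-dihydro-6H-isochromen-3-yl]allyl acetate | CC(=O)OC/C=C/C1=CC2=CC(=O)[C@@](C)(O[Si](CC)(CC)CC)C(=O)C2=CO1
F4 | step 15 | (E)-3-[(7R)-7-methyl-6,8-dioxo-7-(triethylsilyloxy)-5,6,7,8-tetrahydro-1H-isochromen-3-yl]allyl acetate | CC(=O)OC/C=C/C1=CC2=C(CO1)C(=O)[C@](C)(O[Si](CC)(CC)CC)C(=O)C2
F5 | step 15 | (E)-3-[(6R,7R)-6-hydroxy-7-methyl-8-oxo-7-(triethylsilyloxy)-5,6,7,8-tetrahydro-1H-isochromen-3-yl]allyl acetate | CC(=O)OC/C=C/C1=CC2=C(CO1)C(=O)[C@](C)(O[Si](CC)(CC)CC)[C@H](O)C2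
F6 | step 19 | (7S)-3-[(E)-3-acetoxyprop-1-enyl]-6-(tert-butyldimethylsilyloxy)-7-methyl-8-oxo-7,8-dihydro-1H-isochromen-7-yl 2,4-bis(tert-butyldimethylsilyloxy)-6-methylbenzoate | CC(=O)OC/C=C/C1=CC2=C(CO1)C(=O)[C@@](C)(OC(=O)c1c(C)cc(O[Si](C)(C)C(C)(C)C)cc1O[Si](C)(C)C(C)(C)C)C(O[Si](C)(C)C(C)(C)C)=C2
F7 | step 19 | aldol adduct of 21 (through C5) and 26, a β-hydroxy ketone, mixture of epimers at C5 and at the carbinol carbon | CC(=O)OC/C=C/C1=CC2=C(CO1)C(=O)[C@@](C)(OC(=O)c1c(C)cc(O[Si](C)(C)C(C)(C)C)cc1O[Si](C)(C)C(C)(C)C)C(=O)C2C(O)/C=C/C1=CC2=C(CO1)C(=O)[C@](C)(O)[C@H](OC(=O)c1c(C)cc(O[Si](C)(C)C(C)(C)C)cc1O[Si](C)(C)C(C)(C)C)C2
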